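**Retrosynthetic overview**

1. Target 14 is the dienol tautomer of a 3-alkylcyclohexane-1,2,4,5-tetraone. With the ring numbered C1(=O), C2(OH), C3(side chain), C4(=O), C5(OH), C6(H), it is cut at C2–C3 and C5–C6 into two 2-oxo acid triads: C3–C4–C5 from ethyl (17E)-2-oxodocos-17-enoate 9 and C6–C1–C2 from pyruvoyl chloride 11.
2. Enabling feature: each OH-bearing ring carbon (C2, C5) is a former carboxyl carbon, 1,3 to a ring carbonyl (C4, C1) and bonded to the α-carbon of the other unit (C3, C6). Two head-to-tail Claisen acylations of two 2-oxo acid units therefore give the ring directly at the quinone oxidation level, with no oxidant and no protecting group.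
3. Key step (one flask): O-acylation of the enol of 9 by 11, DMAP-relayed O→C acyl shift (C2–C3), then Dieckmann closure (C5–C6); the six-membered carbocycle is the only ring and is formed last.
4. 9 comes from the Grignard reagent of (E)-20-bromoicos-5-ene 5 and diethyl oxalate. 5 comes from purchased (E)-dec-5-en-1-ol 1 by Appel bromination and copper-catalysed coupling with 1,10-dibromodecane; the E-alkene is bought and never touched.
5. 11 is made in one step from pyruvic acid.

Key step: step 5

Assumption: (E)-dec-5-en-1-ol is purchased geometrically pure, so no step has to set the side-chain alkene geometry; 14 is handled as the 2,5-dihydroxy-1,4-benzoquinone tautomer.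

**Step 1**
Reactants: 1 (E)-dec-5-en-1-ol
Product: 2 (E)-1-bromodec-5-ene
Conditions: CBr4 (1.2 equiv), PPh3 (1.25 equiv), CH2Cl2, 0 → 23 °C
Reagents that add atoms: carbon tetrabromide, BrC(Br)(Br)Br
Why: Appel reaction; the primary hydroxyl is activated by PPh3/CBr4 and displaced by bromide in an SN2 step under neutral conditions that leave the remote E-alkene untouched, and no stereocentre is involved.

**Step 2**
Reactants: 2 (E)-1-bromodec-5-ene; 3 1,10-dibromodecane
Product: 5 (E)-20-bromoicos-5-ene, via (E)-dec-5-enylmagnesium bromide 4 (not isolated)
Conditions: Mg, THF, 23–35 °C; then addition to 3 (3 equiv), Li2CuCl4 (3 mol%), THF, −10 → 0 °C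
Reagents that add atoms: none
Why: Copper-catalysed sp3–sp3 Grignard cross-coupling (Kochi–Tamura type) of a primary alkyl bromide; the threefold excess of the symmetrical dibromide should favour monocoupling, and the alkene geometry is not affected.

**Step 3**
Reactants: 5 (E)-20-bromoicos-5-ene; 6 diethyl oxalate
Product: 9 ethyl (17E)-2-oxodocos-17-enoate, via (E)-icos-15-enylmagnesium bromide 7 (not isolated), via magnesium hemiketal alkoxide 8 (not isolated)
Conditions: Mg, I2 (cat.), THF, 45 °C; then addition to 6 (3 equiv), THF, −78 °C; 1 M HCl, −78 → 0 °C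
Reagents that add atoms: none
Why: Mono-addition of a Grignard reagent to a dialkyl oxalate, the standard 2-oxo ester synthesis; inverse addition into excess 6 at −78 °C should stop at the tetrahedral adduct 8, which releases the ketone only on acidic quench, so no second addition occurs.

**Step 4**
Reactants: 10 pyruvic acid
Product: 11 pyruvoyl chloride (2-oxopropanoyl chloride)
Conditions: Cl2CHOMe (1.0 equiv), neat, 50 °C; distillation under reduced pressure, used at once
Reagents that add atoms: α,α-dichloromethyl methyl ether, COC(Cl)Cl
Why: Acid chloride formation with α,α-dichloromethyl methyl ether, the established preparation of this acid chloride; the reagent is converted to methyl formate and HCl and is mild enough to leave the ketone alone.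

**Step 5**
Reactants: 9 ethyl (17E)-2-oxodocos-17-enoate; 11 pyruvoyl chloride
Product: 14 2,5-dihydroxy-3-[(14E)-nonadec-14-en-1-yl]cyclohexa-2,5-diene-1,4-dione, via enol ester 12 (not isolated), via triketo ester 13 (not isolated)
Conditions: Et3N (2.5 equiv), DMAP (0.2 equiv), THF, −20 °C, then 11 (1.2 equiv), −20 → 23 °C; then t-BuOK (5 equiv), THF, 0 → 23 °C; then 1 M HCl
Reagents that add atoms: none
Why: Proposed new method: Et3N enolizes only 9 (soft enolization of the C–H next to the 2-oxo ester) and the enol oxygen is acylated by 11, which cannot form a ketene because its acyl carbon bears no α-hydrogen, to give enol ester 12; DMAP then attacks the oxalyl-type ester carbonyl of 12 and returns the pyruvoyl group to the α-carbon of the released keto-ester enolate (O→C acyl shift, new C2–C3 bond), and the C-acylated product 13 is drained from the equilibrium as its highly stabilized enolate. t-BuOK converts this enolate into the dianion by deprotonating the terminal methyl ketone, whose carbanion attacks the ethyl ester in a Dieckmann condensation (new C5–C6 bond) that closes the only ring, the six-membered carbocycle, in the 6-(enolendo)-exo-trig mode and expels ethoxide to give the dianion of the cyclohexane-1,2,4,5-tetraone, which is the dianion of quinone 14 and is released by acid. The closest known reaction types are the one-flask acid chloride O-acylation followed by cyanide- or DMAP-catalysed rearrangement of enol esters to 2-acyl-1,3-dicarbonyl compounds, the Dieckmann condensation, and the base-induced self-condensation of 2-oxo esters to 3,6-dialkyl-2,5-dihydroxy-1,4-benzoquinones, the laboratory counterpart of the head-to-tail union of two arylpyruvate units that builds the same ring in the terphenylquinones; new here is the crossed, directed version on the enol of a 2-oxo ester. No stereocentre is created, since C3 of 13 is enolized and ends as an sp2 ring carbon, and the geometry of enol ester 12 is irrelevant. The step needs crossed instead of statistical pairing and Claisen instead of aldol reactivity: pairing is fixed because 9 enters only as the enol nucleophile and the pyruvate unit only as the acid chloride electrophile, the second C–C bond is formed intramolecularly through a six-membered ring, and after the acyl shift the ketone carbonyls flanking C3 are masked in the enolate so that the ester is the only electrophile within reach of the methyl carbanion, while the doubly vinylogous carboxylate dianion of 14 is the thermodynamic sink.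

**Compound list**

1 | (E)-dec-5-en-1-ol | CCCC/C=C/CCCCO | starting material
2 | (E)-1-bromodec-5-ene | CCCC/C=C/CCCCBr | intermediate
3 | 1,10-dibromodecane | BrCCCCCCCCCCBr | starting material
4 | (E)-dec-5-enylmagnesium bromide | CCCC/C=C/CCCC[Mg]Br | intermediate
5 | (E)-20-bromoicos-5-ene | CCCC/C=C/CCCCCCCCCCCCCCBr | intermediate
6 | diethyl oxalate | CCOC(=O)C(=O)OCC | starting material
7 | (E)-icos-15-enylmagnesium bromide | CCCC/C=C/CCCCCCCCCCCCCC[Mg]Br | intermediate
8 | bromomagnesium salt of ethyl (17E)-2-ethoxy-2-hydroxydocos-17-enoate (racemic tetrahedral adduct) | CCCC/C=C/CCCCCCCCCCCCCCC(OCC)(O[Mg]Br)C(=O)OCC | intermediate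
9 | ethyl (17E)-2-oxodocos-17-enoate | CCCC/C=C/CCCCCCCCCCCCCCC(=O)C(=O)OCC | intermediate
10 | pyruvic acid | CC(=O)C(=O)O | starting material
11 | pyruvoyl chloride (2-oxopropanoyl chloride) | CC(=O)C(=O)Cl | intermediate
12 | ethyl (2Z,17E)-2-[(2-oxopropanoyl)oxy]docosa-2,17-dienoate | CCCC/C=C/CCCCCCCCCCCCC/C=C(\OC(=O)C(C)=O)C(=O)OCC | intermediate
13 | ethyl 3-[(14E)-nonadec-14-en-1-yl]-2,4,5-trioxohexanoate (racemic at C3, present as its enolate; neutral form drawn) | CCCC/C=C/CCCCCCCCCCCCCC(C(=O)C(C)=O)C(=O)C(=O)OCC | intermediate
14 | 2,5-dihydroxy-3-[(14E)-nonadec-14-en-1-yl]cyclohexa-2,5-diene-1,4-dione | CCCC/C=C/CCCCCCCCCCCCCC1=C(O)C(=O)C=C(O)C1=O | target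

**Step count and risks**

Total step count: 5. Longest linear sequence: 4 steps (steps 1, 2, 3 and 5); step 4 is a one-step side branch.

Steps most likely to fail:

1. Step 5 (proposed new method). The acyl shift may not reach completion, so that tert-butoxide cleaves the remaining oxalyl-type enol ester and the two units separate. The pyruvoyl methyl ketone may also self-condense in aldol fashion, or the ring closure may stop at the open-chain enolate. The fallback uses the standard arene-oxidation route to alkyl dihydroxybenzoquinones; it sets out from bromide 2 (through its Grignard reagent 4) and rejoins the route at 14. Reagent 4 is coupled under Li2CuCl4 catalysis with excess 1,9-dibromononane (BrCCCCCCCCCBr) to give (E)-19-bromononadec-5-ene F1. 1,2,4,5-Tetramethoxybenzene (COc1cc(OC)c(OC)cc1OC) is lithiated with n-BuLi in THF at 0 °C to (2,3,5,6-tetramethoxyphenyl)lithium F2 and alkylated with F1 (DMPU co-solvent) to give 3-[(14E)-nonadec-14-en-1-yl]-1,2,4,5-tetramethoxybenzene F3. Oxidative demethylation with (NH4)2Ce(NO3)6 in MeCN/H2O at 0 °C should give 2,5-dimethoxy-3-[(14E)-nonadec-14-en-1-yl]cyclohexa-2,5-diene-1,4-dione F4. Hydrolysis of its two vinylogous ester groups (2 M NaOH, EtOH/H2O, then HCl) should give 14.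

2. Step 2. Radical 5-exo cyclization can occur during magnesium insertion into the hex-5-enyl-type bromide, and double coupling on the symmetrical dibromide would give a product that is hard to separate. The fallback reverses the polarity and uses a monofunctional partner; it sets out from 2 (now the electrophile) and rejoins at 5. Purchased 2-[(10-bromodecyl)oxy]tetrahydro-2H-pyran (BrCCCCCCCCCCOC1CCCCO1) is converted with Mg in THF into {10-[(tetrahydro-2H-pyran-2-yl)oxy]decyl}magnesium bromide F5. This is coupled with 2 under Li2CuCl4 catalysis to give 2-{[(15E)-icos-15-en-1-yl]oxy}tetrahydro-2H-pyran F6. Acetal cleavage (TsOH, MeOH) gives (E)-icos-15-en-1-ol F7, and Appel bromination (CBr4, PPh3, CH2Cl2) gives 5.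

3. Step 3. A second addition of the Grignard reagent to the keto ester, or Wurtz-type homocoupling during formation of the long-chain Grignard reagent, would lower the return. The fallback makes the 2-oxo ester by umpolung alkylation; it sets out from 5 and rejoins at 9. Ethyl 1,3-dithiane-2-carboxylate (CCOC(=O)C1SCCCS1) is deprotonated (NaH, DMF/toluene, 0 °C) and alkylated with 5 to give ethyl 2-[(15E)-icos-15-en-1-yl]-1,3-dithiane-2-carboxylate F8. Alkylative dithioacetal hydrolysis (MeI, CaCO3, MeCN/H2O, 50 °C), which spares the alkene, gives 9.

**Further compounds**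

F1 | step 5 | (E)-19-bromononadec-5-ene | CCCC/C=C/CCCCCCCCCCCCCBr
F2 | step 5 | (2,3,5,6-tetramethoxyphenyl)lithium | [Li]c1c(OC)c(OC)cc(OC)c1OC
F3 | step 5 | 3-[(14E)-nonadec-14-en-1-yl]-1,2,4,5-tetramethoxybenzene | CCCC/C=C/CCCCCCCCCCCCCc1c(OC)c(OC)cc(OC)c1OC
F4 | step 5 | 2,5-dimethoxy-3-[(14E)-nonadec-14-en-1-yl]cyclohexa-2,5-diene-1,4-dione | CCCC/C=C/CCCCCCCCCCCCCC1=C(OC)C(=O)C=C(OC)C1=O
F5 | step 2 | {10-[(tetrahydro-2H-pyran-2-yl)oxy]decyl}magnesium bromide | Br[Mg]CCCCCCCCCCOC1CCCCO1
F6 | step 2 | 2-{[(15E)-icos-15-en-1-yl]oxy}tetrahydro-2H-pyran (racemic acetal) | CCCC/C=C/CCCCCCCCCCCCCCOC1CCCCO1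
F7 | step 2 | (E)-icos-15-en-1-ol | CCCC/C=C/CCCCCCCCCCCCCCO
F8 | step 3 | ethyl 2-[(15E)-icos-15-en-1-yl]-1,3-dithiane-2-carboxylate | CCCC/C=C/CCCCCCCCCCCCCCC1(C(=O)OCC)SCCCS1
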